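The target is a constitutional isomer of an aryl ferulate, and the plan rests on that. Ring C is cut at O1–C2 and at C4–C4a, which leads back to the ferulic ester of the ring A oxygen that becomes O1. In one flask, light shifts the feruloyl group from O1 to the neighbouring carbon C4a (photo-Fries). A chiral bifunctional thiourea then adds the freed O1–H to C2 (oxa-Michael) and sets (2S). The step exploits the ortho pair O1/C4a of ring A. The prenyl group on C8 blocks the other ortho carbon, and silyl ethers on O5 and O7 leave O1 as the only ring-closing oxygen, so only the 8-prenyl flavanone can form.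

Key step: step 5

Assumption: a first screen of the quinine- and quinidine-derived thioureas will show which one opens the Si face of C2 to O1, and the route is written for that catalyst. The sense is to be confirmed on 10 by circular dichroism.

TBS = tert-butyldimethylsilyl; prenyl = 3-methylbut-2-en-1-yl.

Step 1
Reactants: 1 phloroglucinol (benzene-1,3,5-triol); 2 prenyl bromide (1-bromo-3-methylbut-2-ene)
Product: 3 2-prenylphloroglucinol [2-(3-methylbut-2-en-1-yl)benzene-1,3,5-triol]
Conditions: KOH (1 equiv), H2O, 0 °C to rt, 1 in twofold excess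
Reagents that add atoms: none
Why: C-alkylation of the ambident phloroglucinolate, whose oxygen atoms are masked by hydrogen bonding in water, should give one monoalkyl product because the three ring carbons are equivalent, and the excess of 1 limits polyalkylation.

Step 2
Reactants: 3 2-prenylphloroglucinol
Product: 4 3,5-bis(TBSO)-2-prenylphenol
Conditions: TBSCl (2.0 equiv), imidazole (2.2 equiv), DMF–CH2Cl2, 0 °C
Reagents that add atoms: tert-butyldimethylsilyl chloride (TBSCl), CC(C)(C)[Si](C)(C)Cl
Why: Sterically governed O-silylation takes the open hydroxyl para to the prenyl group and one of the two equivalent hydroxyls beside it, in either order leading to the same compound, while the last hydroxyl is squeezed against the prenyl chain and reacts slowest.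

Step 3
Reactants: 5 (E)-ferulic acid
Product: 7 (E)-3-[4-(TBSO)-3-methoxyphenyl]acrylic acid, via silyl ester 6 (not isolated)
Conditions: TBSCl (2.2 equiv), imidazole, DMF, rt; then AcOH–THF–H2O, rt
Reagents that add atoms: tert-butyldimethylsilyl chloride (TBSCl), CC(C)(C)[Si](C)(C)Cl
Why: Exhaustive silylation followed by chemoselective hydrolysis works because a silyl ester is far more labile to aqueous acetic acid than an aryl silyl ether, and the E alkene is untouched.

Step 4
Reactants: 4 3,5-bis(TBSO)-2-prenylphenol; 7 (E)-3-[4-(TBSO)-3-methoxyphenyl]acrylic acid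
Product: 8 3,5-bis(TBSO)-2-prenylphenyl (E)-3-[4-(TBSO)-3-methoxyphenyl]acrylate
Conditions: DCC, DMAP (10 mol %), CH2Cl2, 0 °C to rt
Reagents that add atoms: none
Why: Steglich esterification puts the feruloyl group on the only free hydroxyl of 4, the oxygen that later becomes O1, under neutral conditions that spare the silyl ethers and the prenyl group.

Step 5
Reactants: 8 3,5-bis(TBSO)-2-prenylphenyl (E)-3-[4-(TBSO)-3-methoxyphenyl]acrylate
Product: 10 (2S)-5,7-bis(TBSO)-2-[4-(TBSO)-3-methoxyphenyl]-8-prenylchroman-4-one, via chalcone 9 (not isolated)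
Conditions: hν (Pyrex-filtered medium-pressure Hg lamp, λ > 290 nm), degassed toluene (5 mM), 15 °C; lamp off, concentrate in the same flask to 0.1 M, then quinine- or quinidine-derived 1-[3,5-bis(trifluoromethyl)phenyl]-3-(6'-methoxy-9-epi-cinchonan-9-yl)thiourea (10 mol %, the pseudoenantiomer that gives (2S)-10 being chosen by trial), 0 °C
Reagents that add atoms: none
Why: Excitation of the aryl ferulate breaks the O1–acyl bond homolytically, and the caged phenoxyl/feruloyl radical pair recombines at the ortho carbon C4a and tautomerises to the 2'-hydroxychalcone 9 (photo-Fries rearrangement of an aryl cinnamate, which forms C4–C4a and leaves no reagent or by-product in the flask). In the dark the thiourea N–H bonds of the catalyst bind the enone carbonyl while its quinuclidine nitrogen takes the proton of the chelated O1–H, and the phenoxide adds to C2 (bifunctional-amine-catalysed intramolecular oxa-Michael addition of an o-enoylphenol, the laboratory counterpart of the chalcone isomerase reaction). Ring C closes in the 6-endo-trig mode, and the rearrangement itself closes no ring. The only new stereocentre, C2, is under catalyst control, because the chiral pocket presents the Si face of the E-configured C2 to O1, which gives (2S). The site selectivity is built into 8: the prenyl group occupies the second ortho carbon C8, the para carbon C6 lies between two bulky silyl ethers and its acyl product cannot cyclise, and O5 and O7 are silylated so that only O1 can close the ring, which excludes the 6-prenyl isomer. Z ester formed by photoisomerisation stays in the photoequilibrium and drains through the same radical pair, and degassing protects the prenyl group from sensitised oxygenation, while low temperature and a stop at high conversion guard C2 against the reverse reaction.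

Step 6
Reactants: 10 (2S)-5,7-bis(TBSO)-2-[4-(TBSO)-3-methoxyphenyl]-8-prenylchroman-4-one
Product: 11 (2S)-5,7-dihydroxy-2-(4-hydroxy-3-methoxyphenyl)-8-prenylchroman-4-one (target)
Conditions: Et3N·3HF, THF, 0 °C to rt
Reagents that add atoms: none
Why: Fluoride-driven cleavage of the three aryl silyl ethers in a slightly acidic medium releases each phenol in protonated form, so no phenoxide can trigger the retro-oxa-Michael opening that would scramble C2, and the prenyl group is not protonated.

Compound list
1 | phloroglucinol | Oc1cc(O)cc(O)c1 | starting material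
2 | prenyl bromide | CC(C)=CCBr | starting material
3 | 2-prenylphloroglucinol | CC(C)=CCc1c(O)cc(O)cc1O | intermediate
4 | 3,5-bis(TBSO)-2-prenylphenol | CC(C)=CCc1c(O)cc(O[Si](C)(C)C(C)(C)C)cc1O[Si](C)(C)C(C)(C)C | intermediate
5 | (E)-ferulic acid | COc1cc(/C=C/C(=O)O)ccc1O | starting material
6 | TBS (E)-3-[4-(TBSO)-3-methoxyphenyl]acrylate (silyl ester, not isolated) | COc1cc(/C=C/C(=O)O[Si](C)(C)C(C)(C)C)ccc1O[Si](C)(C)C(C)(C)C | intermediate
7 | (E)-3-[4-(TBSO)-3-methoxyphenyl]acrylic acid | COc1cc(/C=C/C(=O)O)ccc1O[Si](C)(C)C(C)(C)C | intermediate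
8 | 3,5-bis(TBSO)-2-prenylphenyl (E)-3-[4-(TBSO)-3-methoxyphenyl]acrylate | COc1cc(/C=C/C(=O)Oc2cc(O[Si](C)(C)C(C)(C)C)cc(O[Si](C)(C)C(C)(C)C)c2CC=C(C)C)ccc1O[Si](C)(C)C(C)(C)C | intermediate
9 | (E)-1-[2-hydroxy-4,6-bis(TBSO)-3-prenylphenyl]-3-[4-(TBSO)-3-methoxyphenyl]prop-2-en-1-one (chalcone, not isolated) | COc1cc(/C=C/C(=O)c2c(O)c(CC=C(C)C)c(O[Si](C)(C)C(C)(C)C)cc2O[Si](C)(C)C(C)(C)C)ccc1O[Si](C)(C)C(C)(C)C | intermediate
10 | (2S)-5,7-bis(TBSO)-2-[4-(TBSO)-3-methoxyphenyl]-8-prenylchroman-4-one | COc1cc([C@@H]2CC(=O)c3c(O[Si](C)(C)C(C)(C)C)cc(O[Si](C)(C)C(C)(C)C)c(CC=C(C)C)c3O2)ccc1O[Si](C)(C)C(C)(C)C | intermediate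
11 | (2S)-5,7-dihydroxy-2-(4-hydroxy-3-methoxyphenyl)-8-prenylchroman-4-one | COc1cc([C@@H]2CC(=O)c3c(O)cc(O)c(CC=C(C)C)c3O2)ccc1O | target

Total step count: 6. Longest linear sequence: 5 (steps 1, 2, 4, 5, 6).

Steps most likely to fail

Step 5. The excited ferulate may lose its energy by E/Z isomerisation and cage escape faster than the acyl group migrates. Part of the migration may go to the para carbon. Facial selectivity in the reversible ring closure may also be poor.
- The fallback sets out from 4 and 7 and comes back at 10. Both events are replaced by ground-state chemistry, and the stereocentre is secured by resolution instead of asymmetric ring closure.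
- Acid 7 is converted with oxalyl chloride and catalytic DMF into (E)-4-O-TBS-feruloyl chloride F1.
- Phenol 4 is turned with EtMgBr in toluene into its bromomagnesium phenoxide F2.
- F2 is C-acylated by F1 at the free ortho carbon through a magnesium-chelated transition state (ortho-coordinated acylation of a metal phenoxide). This gives chalcone 9, now isolated.
- Catalytic DBU in toluene closes 9 to the racemic silylated flavanone F3.
- Asymmetric transfer hydrogenation with RuCl(p-cymene)[(R,R)-TsDPEN] and HCO2H–Et3N is run as a kinetic resolution. It should reduce the (2R) enantiomer to the cis-(2R,4R)-flavan-4-ol F4 and leave the (2S) ketone 10, which is separated by chromatography.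

Step 2. Silylation may not stop at the bis stage, and the silyl groups may spread over the three hydroxyls.
- The fallback sets out from 1 and 2 and comes back at 4. The order of events is inverted.
- Compound 1, whose hydroxyls are all equivalent, is silylated with two equivalents of TBSCl and imidazole to 3,5-bis(TBSO)phenol F5, which is separable from the mono and tris ethers.
- NaH in toluene gives the sodium phenoxide F6, which is alkylated by 2 on carbon as a contact ion pair in the non-polar solvent.
- The two ortho carbons are equivalent and the para carbon is shielded by two silyl ethers, so 4 should result.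

Step 1. The very nucleophilic phenolate may undergo polyalkylation, O-alkylation and dearomatising double alkylation at one carbon.
- The fallback sets out from 1 and comes back at 3. Phenolate alkylation is replaced by directed ortho-metalation.
- Compound 1 is protected with MOMCl and iPr2NEt as 1,3,5-tris(methoxymethoxy)benzene F7.
- n-BuLi in THF at 0 °C lithiates F7 between two acetal oxygens to the aryllithium F8.
- Compound 2 alkylates F8 once to 2-prenyl-1,3,5-tris(methoxymethoxy)benzene F9.
- Dilute HCl in MeOH at rt removes the three acetals to give 3.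

Further compounds
F1 | step 5 | (E)-3-[4-(TBSO)-3-methoxyphenyl]acryloyl chloride | COc1cc(/C=C/C(=O)Cl)ccc1O[Si](C)(C)C(C)(C)C
F2 | step 5 | bromomagnesium 3,5-bis(TBSO)-2-prenylphenoxide | CC(C)=CCc1c([O-])cc(O[Si](C)(C)C(C)(C)C)cc1O[Si](C)(C)C(C)(C)C.[Mg+2].[Br-]
F3 | step 5 | racemic 5,7-bis(TBSO)-2-[4-(TBSO)-3-methoxyphenyl]-8-prenylchroman-4-one | COc1cc(C2CC(=O)c3c(O[Si](C)(C)C(C)(C)C)cc(O[Si](C)(C)C(C)(C)C)c(CC=C(C)C)c3O2)ccc1O[Si](C)(C)C(C)(C)C
F4 | step 5 | cis-(2R,4R)-5,7-bis(TBSO)-2-[4-(TBSO)-3-methoxyphenyl]-8-prenylchroman-4-ol | COc1cc([C@H]2C[C@@H](O)c3c(O[Si](C)(C)C(C)(C)C)cc(O[Si](C)(C)C(C)(C)C)c(CC=C(C)C)c3O2)ccc1O[Si](C)(C)C(C)(C)C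
F5 | step 2 | 3,5-bis(TBSO)phenol | Oc1cc(O[Si](C)(C)C(C)(C)C)cc(O[Si](C)(C)C(C)(C)C)c1
F6 | step 2 | sodium 3,5-bis(TBSO)phenoxide | [Na+].[O-]c1cc(O[Si](C)(C)C(C)(C)C)cc(O[Si](C)(C)C(C)(C)C)c1
F7 | step 1 | 1,3,5-tris(methoxymethoxy)benzene | COCOc1cc(OCOC)cc(OCOC)c1
F8 | step 1 | 2,4,6-tris(methoxymethoxy)phenyllithium | [Li]c1c(OCOC)cc(OCOC)cc1OCOC
F9 | step 1 | 2-prenyl-1,3,5-tris(methoxymethoxy)benzene | COCOc1cc(OCOC)c(CC=C(C)C)c(OCOC)c1
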